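**Retrosynthetic overview**

1. The target, (5S,9S,10S,14S)-labda-7,13(16)-diene-14,15-diyl diacetate (labdane numbering throughout), is traced back through its 14,15-acetonide to a C3 ketone. The C4 gem-dimethyl group and the trans H5 come from reductive methylation of a 4-methyl-4-en-3-one, and that enone from a 1,4-dien-3-one.
2. The strategy rests on the fact that the quaternary carbon C10 lies para to C3 and ortho to C5 within ring A. Ring A is therefore carried as an aromatic 2,4-dimethylphenol (OH on C3, methyls on C4 and C10) bearing at C5 the chain C6–C7=C8(C17)–C9. Attack of the phenoxide para carbon C10 on a π-allyl terminus at C9 forms C9–C10, closes ring B with C7=C8 in place, and dearomatises ring A.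
3. The cyclisation substrate is a Z-allylic methyl carbonate. The C9–C11 bond comes from a Z-enal and a homoallyllithium, C9 is set by oxidation and Corey–Bakshi–Shibata reduction, and the Z C7=C8 olefin by Still–Gennari olefination of an arylacetaldehyde.
4. The arene comes from 2-bromo-1,3-dimethylbenzene (nitro to phenol, bromide to CH2CH2OH). The side chain C11–C16 with C14 comes from methyl (R)-glycerate acetonide via the alkyne, ethylene enyne metathesis and diene hydroboration.
5. Ring order: ring A enters as the arene; ring B is the only ring formed, in step 19.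

Key step: step 19

Assumption: a single enantiomer of the bis(phosphanylbenzamide) ligand is used in step 19; which of the two is the matched partner of the (9S)-carbonate cannot be predicted and would be settled by running both.

Remark: TBS = tert-butyldimethylsilyl; compound 22 is carried as the mixture of its two C9 epimers because C9 is reset in steps 15 and 16.

**Route**

Step 1
Reactants: 1 2-bromo-1,3-dimethylbenzene
Product: 2 2-bromo-1,3-dimethyl-4-nitrobenzene
Conditions: HNO3 (1.05 equiv), H2SO4, AcOH, 0 °C → rt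
Reagents that add atoms: nitric acid, O[N+](=O)[O-]
Why: Electrophilic aromatic nitration, in which both methyl groups direct to C4 (ortho to one, para to the other) while the position para to bromine is meta to both, so the 4-nitro isomer should dominate.

Step 2
Reactants: 2 2-bromo-1,3-dimethyl-4-nitrobenzene
Product: 3 3-bromo-2,4-dimethylaniline
Conditions: H2 (1 atm), 5% Pt/C (sulfided), EtOAc, rt
Reagents that add atoms: none
Why: Catalytic hydrogenation of a nitroarene over sulfided platinum on carbon, a catalyst chosen because it leaves aryl bromides untouched.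

Step 3
Reactants: 3 3-bromo-2,4-dimethylaniline
Product: 5 3-bromo-2,4-dimethylphenol, via diazonium hydrogen sulfate 4 (not isolated)
Conditions: NaNO2, aq H2SO4, 0 °C; then run into boiling dilute H2SO4
Reagents that add atoms: water, O (phenol oxygen); sodium nitrite, [Na+].[O-]N=O (second nitrogen of intermediate 4 only); sulfuric acid, OS(=O)(=O)O (counter-ion of intermediate 4 only)
Why: Diazotisation followed by thermal hydrolysis of the diazonium salt is the standard conversion of an aniline into a phenol and is not impeded by the ortho methyl group.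

Step 4
Reactants: 5 3-bromo-2,4-dimethylphenol
Product: 6 (3-bromo-2,4-dimethylphenoxy)(tert-butyl)dimethylsilane
Conditions: TBSCl, imidazole, DMF, rt
Reagents that add atoms: tert-butyldimethylsilyl chloride, CC(C)(C)[Si](C)(C)Cl
Why: Imidazole-promoted silylation masks the phenol as an aryl silyl ether that should withstand the organolithium, hydride and oxidation steps that follow.

Step 5
Reactants: 6 (3-bromo-2,4-dimethylphenoxy)(tert-butyl)dimethylsilane
Product: 8 2-{3-[(tert-butyldimethylsilyl)oxy]-2,6-dimethylphenyl}ethan-1-ol, via aryllithium 7 (not isolated)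
Conditions: t-BuLi (2.1 equiv), Et2O, −78 °C; ethylene oxide (3 equiv), −78 °C → rt; H2O
Reagents that add atoms: ethylene oxide, C1CO1; tert-butyllithium, [Li]C(C)(C)C (lithium of intermediate 7 only)
Why: Bromine–lithium exchange followed by epoxide opening adds the two carbons C6 and C7, and the silyloxy group is meta to the lithiated carbon so no silyl migration to carbon is possible.

Step 6
Reactants: 8 2-{3-[(tert-butyldimethylsilyl)oxy]-2,6-dimethylphenyl}ethan-1-ol
Product: 9 2-{3-[(tert-butyldimethylsilyl)oxy]-2,6-dimethylphenyl}acetaldehyde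
Conditions: Dess–Martin periodinane, CH2Cl2, 0 °C → rt; used at once
Reagents that add atoms: none
Why: Dess–Martin oxidation stops at the aldehyde under nearly neutral conditions, which should keep the enolisable arylacetaldehyde from self-condensing.

Step 7
Reactants: 9 2-{3-[(tert-butyldimethylsilyl)oxy]-2,6-dimethylphenyl}acetaldehyde; 10 ethyl 2-[bis(2,2,2-trifluoroethoxy)phosphoryl]propanoate
Product: 11 ethyl (2Z)-4-{3-[(tert-butyldimethylsilyl)oxy]-2,6-dimethylphenyl}-2-methylbut-2-enoate
Conditions: KN(SiMe3)2, 18-crown-6, THF, −78 °C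
Reagents that add atoms: none
Why: Still–Gennari olefination, in which the electron-poor trifluoroethyl phosphonate with a dissociated potassium counter-ion eliminates from the kinetic adduct, should give the Z trisubstituted enoate with the future C9 cis to C6.

Step 8
Reactants: 11 ethyl (2Z)-4-{3-[(tert-butyldimethylsilyl)oxy]-2,6-dimethylphenyl}-2-methylbut-2-enoate
Product: 12 (2Z)-4-{3-[(tert-butyldimethylsilyl)oxy]-2,6-dimethylphenyl}-2-methylbut-2-en-1-ol
Conditions: i-Bu2AlH (2.5 equiv), CH2Cl2, −78 °C; aq Rochelle salt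
Reagents that add atoms: none
Why: 1,2-Reduction of the enoate with i-Bu2AlH at low temperature gives the allylic alcohol without touching the olefin geometry or the aryl silyl ether.

Step 9
Reactants: 12 (2Z)-4-{3-[(tert-butyldimethylsilyl)oxy]-2,6-dimethylphenyl}-2-methylbut-2-en-1-ol
Product: 13 (2Z)-4-{3-[(tert-butyldimethylsilyl)oxy]-2,6-dimethylphenyl}-2-methylbut-2-enal
Conditions: MnO2 (activated, excess), CH2Cl2, rt
Reagents that add atoms: none
Why: Allylic oxidation with MnO2 is neutral and heterogeneous, stops at the aldehyde and should preserve the Z geometry of the α-methyl enal.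

Step 10
Reactants: 14 methyl (R)-2,2-dimethyl-1,3-dioxolane-4-carboxylate
Product: 16 (S)-4-ethynyl-2,2-dimethyl-1,3-dioxolane, via glyceraldehyde acetonide 15 (not isolated)
Conditions: i-Bu2AlH (1.1 equiv), CH2Cl2, −78 °C; then MeOH, K2CO3, dimethyl (1-diazo-2-oxopropyl)phosphonate, −78 → 0 °C
Reagents that add atoms: dimethyl (1-diazo-2-oxopropyl)phosphonate, CC(=O)C(=[N+]=[N-])P(=O)(OC)OC (terminal alkyne carbon)
Why: One-pot half-reduction and Seyferth–Gilbert homologation with the Ohira–Bestmann reagent turns the ester into the alkyne without handling the labile aldehyde, and the C14 stereocentre is not involved (its descriptor changes from R to S only through the priority rules).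

Step 11
Reactants: 16 (S)-4-ethynyl-2,2-dimethyl-1,3-dioxolane
Product: 17 (S)-4-(buta-1,3-dien-2-yl)-2,2-dimethyl-1,3-dioxolane
Conditions: ethylene (1 atm), second-generation Grubbs catalyst RuCl2(=CHPh)(PCy3)(H2IMes) (5 mol%), CH2Cl2, 40 °C
Reagents that add atoms: ethylene, C=C
Why: Ethylene–alkyne cross enyne metathesis converts a terminal alkyne into the 2-substituted 1,3-diene and is known to tolerate propargylic oxygen substituents.

Step 12
Reactants: 17 (S)-4-(buta-1,3-dien-2-yl)-2,2-dimethyl-1,3-dioxolane
Product: 19 3-[(4S)-2,2-dimethyl-1,3-dioxolan-4-yl]but-3-en-1-ol, via homoallylic dialkylborane 18 (not isolated)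
Conditions: disiamylborane (from BH3·SMe2 and 2-methylbut-2-ene, THF, 0 °C), THF, 0 °C; then NaOH, H2O2, 0 °C → rt
Reagents that add atoms: hydrogen peroxide, OO (hydroxyl oxygen); disiamylborane, CC(C)C(C)BC(C)C(C)C (boron and its two alkyl groups in intermediate 18 only)
Why: Hydroboration–oxidation with the bulky dialkylborane should place boron on the terminal carbon of the monosubstituted vinyl group in preference to the 1,1-disubstituted, oxygen-flanked olefin, as is known for 2-substituted butadienes.

Step 13
Reactants: 19 3-[(4S)-2,2-dimethyl-1,3-dioxolan-4-yl]but-3-en-1-ol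
Product: 20 (S)-4-(4-iodobut-1-en-2-yl)-2,2-dimethyl-1,3-dioxolane
Conditions: I2, PPh3, imidazole, CH2Cl2, 0 °C
Reagents that add atoms: iodine, II
Why: Appel-type iodination of the primary alcohol proceeds by SN2 displacement under conditions that leave the acetonide and the olefin alone.

Step 14
Reactants: 20 (S)-4-(4-iodobut-1-en-2-yl)-2,2-dimethyl-1,3-dioxolane; 13 (2Z)-4-{3-[(tert-butyldimethylsilyl)oxy]-2,6-dimethylphenyl}-2-methylbut-2-enal
Product: 22 (2Z)-1-{3-[(tert-butyldimethylsilyl)oxy]-2,6-dimethylphenyl}-7-[(4S)-2,2-dimethyl-1,3-dioxolan-4-yl]-3-methylocta-2,7-dien-4-ol (both C4 epimers; C4 is labdane C9), via homoallyllithium 21 (not isolated)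
Conditions: 20, t-BuLi (2.0 equiv), Et2O/pentane, −78 °C; then 13, −78 °C; H2O
Reagents that add atoms: tert-butyllithium, [Li]C(C)(C)C (lithium of intermediate 21 only)
Why: Iodine–lithium exchange followed by 1,2-addition of the primary alkyllithium to the enal forms the C9–C11 bond, and no control at C9 is expected or needed because the carbinol is reset in steps 15 and 16.

Step 15
Reactants: 22 (2Z)-1-{3-[(tert-butyldimethylsilyl)oxy]-2,6-dimethylphenyl}-7-[(4S)-2,2-dimethyl-1,3-dioxolan-4-yl]-3-methylocta-2,7-dien-4-ol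
Product: 23 (2Z)-1-{3-[(tert-butyldimethylsilyl)oxy]-2,6-dimethylphenyl}-7-[(4S)-2,2-dimethyl-1,3-dioxolan-4-yl]-3-methylocta-2,7-dien-4-one
Conditions: Dess–Martin periodinane, CH2Cl2, 0 °C → rt
Reagents that add atoms: none
Why: Dess–Martin oxidation of the secondary allylic alcohol gives the enone under conditions mild enough for the Z olefin, the acetonide and the silyl ether.

Step 16
Reactants: 23 (2Z)-1-{3-[(tert-butyldimethylsilyl)oxy]-2,6-dimethylphenyl}-7-[(4S)-2,2-dimethyl-1,3-dioxolan-4-yl]-3-methylocta-2,7-dien-4-one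
Product: 24 (2Z,4S)-1-{3-[(tert-butyldimethylsilyl)oxy]-2,6-dimethylphenyl}-7-[(4S)-2,2-dimethyl-1,3-dioxolan-4-yl]-3-methylocta-2,7-dien-4-ol
Conditions: (R)-2-methyl-CBS-oxazaborolidine (0.3 equiv), catecholborane (1.8 equiv), toluene, −78 °C; MeOH, then aq NaOH wash
Reagents that add atoms: none
Why: Corey–Bakshi–Shibata reduction, with the α-branched alkenyl group as the large substituent, should deliver hydride to the face that gives the (9S)-alcohol with the (R)-catalyst, and catecholborane at −78 °C does not hydroborate the 1,1-disubstituted olefin.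

Step 17
Reactants: 24 (2Z,4S)-1-{3-[(tert-butyldimethylsilyl)oxy]-2,6-dimethylphenyl}-7-[(4S)-2,2-dimethyl-1,3-dioxolan-4-yl]-3-methylocta-2,7-dien-4-ol
Product: 25 (2Z,4S)-1-{3-[(tert-butyldimethylsilyl)oxy]-2,6-dimethylphenyl}-7-[(4S)-2,2-dimethyl-1,3-dioxolan-4-yl]-3-methylocta-2,7-dien-4-yl methyl carbonate
Conditions: ClCO2Me, pyridine, DMAP (cat.), CH2Cl2, 0 °C
Reagents that add atoms: methyl chloroformate, COC(=O)Cl
Why: Acylation of the secondary alcohol installs the carbonate leaving group with retention at C9, and on ionisation it will release methoxide as the internal base.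

Step 18
Reactants: 25 (2Z,4S)-1-{3-[(tert-butyldimethylsilyl)oxy]-2,6-dimethylphenyl}-7-[(4S)-2,2-dimethyl-1,3-dioxolan-4-yl]-3-methylocta-2,7-dien-4-yl methyl carbonate
Product: 26 methyl (2Z,4S)-1-(3-hydroxy-2,6-dimethylphenyl)-7-[(4S)-2,2-dimethyl-1,3-dioxolan-4-yl]-3-methylocta-2,7-dien-4-yl carbonate
Conditions: n-Bu4NF, AcOH (1:1), THF, 0 °C
Reagents that add atoms: none
Why: Fluoride cleaves the aryl silyl ether rapidly, and buffering with acetic acid keeps the phenol protonated so that it cannot attack the carbonate.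

Step 19
Reactants: 26 methyl (2Z,4S)-1-(3-hydroxy-2,6-dimethylphenyl)-7-[(4S)-2,2-dimethyl-1,3-dioxolan-4-yl]-3-methylocta-2,7-dien-4-yl carbonate
Product: 27 (9S,10R,14S)-14,15-(isopropylidenedioxy)-19-norlabda-1,4,7,13(16)-tetraen-3-one
Conditions: Pd2(dba)3·CHCl3 (2.5 mol%), N,N'-(trans-cyclohexane-1,2-diyl)bis[2-(diphenylphosphanyl)benzamide] (7.5 mol%, using the matched enantiomer), CH2Cl2 (0.005 M), 4 Å sieves, 0 °C → rt
Reagents that add atoms: none
Why: Proposed new method: zerovalent palladium ionises the C9 carbonate with inversion to a cationic π-allyl complex spanning C7–C8–C9, the methoxide set free deprotonates the phenol, and the para carbon C10 of the phenoxide attacks C9 on the face away from palladium; the closest known reaction type is the palladium- or iridium-catalysed intramolecular allylic dearomatisation of para-tethered phenols to spirocyclohexadienones, moved here to a meta tether so that a fused ring results. Ring B (C5–C6–C7=C8–C9–C10) closes in the six-membered endo mode with all three allyl carbons inside the ring, which needs the anti placement of C6 that the Z olefin delivers and that the C8 methyl keeps from relaxing to the syn form; attack at C7 is excluded because it would give a four-membered ring. C9 is set by double inversion, that is net retention from the (9S)-carbonate made in steps 16 and 17. The quaternary centre C10 is set by the face of the arene that meets C9: with ring A turned away from the allyl unit and its C8 methyl, C20 ends on the side of C11, and the chiral ligand is there to reinforce this arrangement. The step needs C-alkylation at the para carbon C10 and not at the ortho carbon C4 or at oxygen: C10 has the larger phenoxide coefficient and the unsubstituted C1–H as neighbour whereas C4 sits next to the solvated oxygen-bearing C3, no alkali cation is present to guide ortho attack, and an O-allyl ether can only form between two molecules and is re-ionised by palladium at high dilution. The C10 methyl prevents rearomatisation, so the cross-conjugated dienone is the end point.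

Step 20
Reactants: 27 (9S,10R,14S)-14,15-(isopropylidenedioxy)-19-norlabda-1,4,7,13(16)-tetraen-3-one
Product: 28 (9S,10R,14S)-14,15-(isopropylidenedioxy)-19-norlabda-4,7,13(16)-trien-3-one
Conditions: [(Ph3P)CuH]6 (0.4 equiv), H2O (2 equiv), benzene/THF, rt
Reagents that add atoms: none
Why: Copper hydride conjugate reduction delivers hydride to the less substituted β-carbon C1 of the cross-conjugated dienone and should leave the tetrasubstituted C4=C5 enone and the isolated olefins untouched.

Step 21
Reactants: 28 (9S,10R,14S)-14,15-(isopropylidenedioxy)-19-norlabda-4,7,13(16)-trien-3-one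
Product: 30 (5R,9S,10R,14S)-14,15-(isopropylidenedioxy)labda-7,13(16)-dien-3-one, via lithium enolate 29 (not isolated)
Conditions: Li (2.2 equiv), t-BuOH (1.0 equiv), NH3(l)/THF, −78 °C; then MeI (excess), −78 → −33 °C
Reagents that add atoms: iodomethane, CI; lithium, [Li] (counter-ion of intermediate 29 only)
Why: Dissolving-metal reductive alkylation of the enone protonates C5 axially on the face opposite the C10 methyl, giving the trans ring fusion, and the regiodefined C3–C4 enolate is then C-methylated to the gem-dimethyl group.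

Step 22
Reactants: 30 (5R,9S,10R,14S)-14,15-(isopropylidenedioxy)labda-7,13(16)-dien-3-one
Product: 32 (5S,9S,10S,14S)-14,15-(isopropylidenedioxy)labda-7,13(16)-diene, via hydrazone 31 (not isolated)
Conditions: N2H4·H2O, KOH, diethylene glycol, 130 °C; then water distilled off, 200 °C
Reagents that add atoms: hydrazine hydrate, NN.O (nitrogen atoms of intermediate 31 only; none remain in 32)
Why: Wolff–Kishner reduction in the Huang–Minlon form removes the C3 carbonyl through the hydrazone and loss of dinitrogen, conditions that acetonides and unconjugated olefins normally withstand.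

Step 23
Reactants: 32 (5S,9S,10S,14S)-14,15-(isopropylidenedioxy)labda-7,13(16)-diene
Product: 33 (5S,9S,10S,14S)-labda-7,13(16)-diene-14,15-diol
Conditions: AcOH/THF/H2O (3:1:1), 45 °C
Reagents that add atoms: none
Why: Mild acid hydrolysis cleaves the terminal acetonide while leaving the trisubstituted and 1,1-disubstituted olefins and the C14 configuration unchanged.

Step 24
Reactants: 33 (5S,9S,10S,14S)-labda-7,13(16)-diene-14,15-diol
Product: 34 (5S,9S,10S,14S)-labda-7,13(16)-diene-14,15-diyl diacetate
Conditions: Ac2O, pyridine, DMAP (cat.), CH2Cl2, rt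
Reagents that add atoms: acetic anhydride, CC(=O)OC(C)=O
Why: DMAP-catalysed acetylation esterifies both the primary and the secondary allylic hydroxyl group without affecting any stereocentre.

**Compound list**

1 | 2-bromo-1,3-dimethylbenzene | Cc1cccc(C)c1Br | starting material
2 | 2-bromo-1,3-dimethyl-4-nitrobenzene | Cc1ccc([N+](=O)[O-])c(C)c1Br | intermediate
3 | 3-bromo-2,4-dimethylaniline | Cc1ccc(N)c(C)c1Br | intermediate
4 | 3-bromo-2,4-dimethylbenzenediazonium hydrogen sulfate | Cc1ccc([N+]#N)c(C)c1Br.OS(=O)(=O)[O-] | intermediate (not isolated)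
5 | 3-bromo-2,4-dimethylphenol | Cc1ccc(O)c(C)c1Br | intermediate
6 | (3-bromo-2,4-dimethylphenoxy)(tert-butyl)dimethylsilane | Cc1ccc(O[Si](C)(C)C(C)(C)C)c(C)c1Br | intermediate
7 | {3-[(tert-butyldimethylsilyl)oxy]-2,6-dimethylphenyl}lithium | Cc1ccc(O[Si](C)(C)C(C)(C)C)c(C)c1[Li] | intermediate (not isolated)
8 | 2-{3-[(tert-butyldimethylsilyl)oxy]-2,6-dimethylphenyl}ethan-1-ol | Cc1ccc(O[Si](C)(C)C(C)(C)C)c(C)c1CCO | intermediate
9 | 2-{3-[(tert-butyldimethylsilyl)oxy]-2,6-dimethylphenyl}acetaldehyde | Cc1ccc(O[Si](C)(C)C(C)(C)C)c(C)c1CC=O | intermediate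
10 | ethyl 2-[bis(2,2,2-trifluoroethoxy)phosphoryl]propanoate | CCOC(=O)C(C)P(=O)(OCC(F)(F)F)OCC(F)(F)F | starting material
11 | ethyl (2Z)-4-{3-[(tert-butyldimethylsilyl)oxy]-2,6-dimethylphenyl}-2-methylbut-2-enoate | CCOC(=O)/C(C)=C\Cc1c(C)ccc(O[Si](C)(C)C(C)(C)C)c1C | intermediate
12 | (2Z)-4-{3-[(tert-butyldimethylsilyl)oxy]-2,6-dimethylphenyl}-2-methylbut-2-en-1-ol | OC/C(C)=C\Cc1c(C)ccc(O[Si](C)(C)C(C)(C)C)c1C | intermediate
13 | (2Z)-4-{3-[(tert-butyldimethylsilyl)oxy]-2,6-dimethylphenyl}-2-methylbut-2-enal | O=C/C(C)=C\Cc1c(C)ccc(O[Si](C)(C)C(C)(C)C)c1C | intermediate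
14 | methyl (R)-2,2-dimethyl-1,3-dioxolane-4-carboxylate | COC(=O)[C@H]1COC(C)(C)O1 | starting material
15 | (R)-2,2-dimethyl-1,3-dioxolane-4-carbaldehyde | O=C[C@H]1COC(C)(C)O1 | intermediate (not isolated)
16 | (S)-4-ethynyl-2,2-dimethyl-1,3-dioxolane | C#C[C@H]1COC(C)(C)O1 | intermediate
17 | (S)-4-(buta-1,3-dien-2-yl)-2,2-dimethyl-1,3-dioxolane | C=CC(=C)[C@H]1COC(C)(C)O1 | intermediate
18 | {3-[(4S)-2,2-dimethyl-1,3-dioxolan-4-yl]but-3-en-1-yl}bis(3-methylbutan-2-yl)borane | C=C(CCB(C(C)C(C)C)C(C)C(C)C)[C@H]1COC(C)(C)O1 | intermediate (not isolated)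
19 | 3-[(4S)-2,2-dimethyl-1,3-dioxolan-4-yl]but-3-en-1-ol | C=C(CCO)[C@H]1COC(C)(C)O1 | intermediate
20 | (S)-4-(4-iodobut-1-en-2-yl)-2,2-dimethyl-1,3-dioxolane | C=C(CCI)[C@H]1COC(C)(C)O1 | intermediate
21 | {3-[(4S)-2,2-dimethyl-1,3-dioxolan-4-yl]but-3-en-1-yl}lithium | C=C(CC[Li])[C@H]1COC(C)(C)O1 | intermediate (not isolated)
22 | (2Z)-1-{3-[(tert-butyldimethylsilyl)oxy]-2,6-dimethylphenyl}-7-[(4S)-2,2-dimethyl-1,3-dioxolan-4-yl]-3-methylocta-2,7-dien-4-ol, both C4 epimers | C=C(CCC(O)/C(C)=C\Cc1c(C)ccc(O[Si](C)(C)C(C)(C)C)c1C)[C@H]1COC(C)(C)O1 | intermediate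
23 | (2Z)-1-{3-[(tert-butyldimethylsilyl)oxy]-2,6-dimethylphenyl}-7-[(4S)-2,2-dimethyl-1,3-dioxolan-4-yl]-3-methylocta-2,7-dien-4-one | C=C(CCC(=O)/C(C)=C\Cc1c(C)ccc(O[Si](C)(C)C(C)(C)C)c1C)[C@H]1COC(C)(C)O1 | intermediate
24 | (2Z,4S)-1-{3-[(tert-butyldimethylsilyl)oxy]-2,6-dimethylphenyl}-7-[(4S)-2,2-dimethyl-1,3-dioxolan-4-yl]-3-methylocta-2,7-dien-4-ol | C=C(CC[C@H](O)/C(C)=C\Cc1c(C)ccc(O[Si](C)(C)C(C)(C)C)c1C)[C@H]1COC(C)(C)O1 | intermediate
25 | (2Z,4S)-1-{3-[(tert-butyldimethylsilyl)oxy]-2,6-dimethylphenyl}-7-[(4S)-2,2-dimethyl-1,3-dioxolan-4-yl]-3-methylocta-2,7-dien-4-yl methyl carbonate | C=C(CC[C@H](OC(=O)OC)/C(C)=C\Cc1c(C)ccc(O[Si](C)(C)C(C)(C)C)c1C)[C@H]1COC(C)(C)O1 | intermediate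
26 | methyl (2Z,4S)-1-(3-hydroxy-2,6-dimethylphenyl)-7-[(4S)-2,2-dimethyl-1,3-dioxolan-4-yl]-3-methylocta-2,7-dien-4-yl carbonate (key-step precursor) | C=C(CC[C@H](OC(=O)OC)/C(C)=C\Cc1c(C)ccc(O)c1C)[C@H]1COC(C)(C)O1 | intermediate
27 | (9S,10R,14S)-14,15-(isopropylidenedioxy)-19-norlabda-1,4,7,13(16)-tetraen-3-one, that is (4aR,5S)-5-{3-[(4S)-2,2-dimethyl-1,3-dioxolan-4-yl]but-3-en-1-yl}-1,4a,6-trimethyl-5,8-dihydronaphthalen-2(4aH)-one (key-step product) | C=C(CC[C@H]1C(C)=CCC2=C(C)C(=O)C=C[C@]12C)[C@H]1COC(C)(C)O1 | intermediate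
28 | (9S,10R,14S)-14,15-(isopropylidenedioxy)-19-norlabda-4,7,13(16)-trien-3-one | C=C(CC[C@H]1C(C)=CCC2=C(C)C(=O)CC[C@]12C)[C@H]1COC(C)(C)O1 | intermediate
29 | lithium 14,15-(isopropylidenedioxy)-19-norlabda-3,7,13(16)-trien-3-olate, H5 α (trans to C20) | C=C(CC[C@H]1C(C)=CC[C@H]2C(C)=C([O-])CC[C@]12C)[C@H]1COC(C)(C)O1.[Li+] | intermediate (not isolated)
30 | (5R,9S,10R,14S)-14,15-(isopropylidenedioxy)labda-7,13(16)-dien-3-one | C=C(CC[C@H]1C(C)=CC[C@H]2C(C)(C)C(=O)CC[C@]12C)[C@H]1COC(C)(C)O1 | intermediate
31 | hydrazone of 30 at C3 | C=C(CC[C@H]1C(C)=CC[C@H]2C(C)(C)C(=NN)CC[C@]12C)[C@H]1COC(C)(C)O1 | intermediate (not isolated)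
32 | (5S,9S,10S,14S)-14,15-(isopropylidenedioxy)labda-7,13(16)-diene | C=C(CC[C@H]1C(C)=CC[C@H]2C(C)(C)CCC[C@]12C)[C@H]1COC(C)(C)O1 | intermediate
33 | (5S,9S,10S,14S)-labda-7,13(16)-diene-14,15-diol | C=C(CC[C@H]1C(C)=CC[C@H]2C(C)(C)CCC[C@]12C)[C@@H](CO)O | intermediate
34 | (5S,9S,10S,14S)-labda-7,13(16)-diene-14,15-diyl diacetate (CNP0289003.1) | C=C(CC[C@H]1C(C)=CC[C@H]2C(C)(C)CCC[C@]12C)[C@@H](COC(C)=O)OC(C)=O | target

**Step count**

Total: 24 steps. Longest linear sequence: 20 steps (steps 1–9, then 14–24, from 2-bromo-1,3-dimethylbenzene). The side-chain branch (steps 10–13) has 4 steps.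

**Steps most likely to fail**

Step 19 (key step). The endo closure of the anti π-allyl complex may be slower than its anti-to-syn isomerisation and β-hydride elimination to dienes. The phenoxide may also react through the ortho carbon C4 or through the wrong arene face. Fallback: the fallback sets out from 24 and comes back at 27 without a metal. Treatment of 24 with hexachloroacetone and PPh3 in CH2Cl2 at −20 °C should give, by SN2 chlorination with inversion and without allylic shift, tert-butyl({3-[(2Z,4R)-4-chloro-7-[(4S)-2,2-dimethyl-1,3-dioxolan-4-yl]-3-methylocta-2,7-dien-1-yl]-2,4-dimethylphenyl}oxy)dimethylsilane F1. CsF in DMF at high dilution would then unmask the phenoxide, whose para carbon C10 displaces chloride at C9 by an intramolecular 6-exo SN2 C-alkylation (phenoxide alkylative dearomatisation). The second inversion restores the C9 configuration of 27. This route removes the isomerisation and elimination channels of the allyl complex. The para-versus-ortho and facial questions remain and would be answered by separation of the dienones.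

Step 21. In liquid ammonia, proton exchange between the enolate and ketone already methylated may spread methylation to C2 and leave unmethylated ketone. Prolonged contact with lithium may also begin to cleave the allylic C14–O bond. Fallback: the fallback sets out from 28 and comes back at 30. Compound 28 is reduced as before with only a slight excess of lithium, the ammonia is evaporated, and enolate 29 is trapped with Me3SiCl/Et3N in THF as the trimethylsilyl enol ether, 14,15-(isopropylidenedioxy)-3-(trimethylsilyloxy)-19-norlabda-3,7,13(16)-triene F2, which is purified. MeLi in THF at 0 °C then regenerates 29 regiospecifically and free of other bases, and MeI in THF/DMPU methylates C4 to give 30.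

Step 22. Hydrazone formation at the C3 carbonyl, hindered by the gem-dimethyl group, may stay incomplete. Hydroxide at 200 °C may also move the 13(16) double bond toward the oxygen-bearing C14. Fallback: the fallback sets out from 30 and comes back at 32 by radical deoxygenation. NaBH4 in MeOH at 0 °C should give (3S,5R,9S,10R,14S)-14,15-(isopropylidenedioxy)labda-7,13(16)-dien-3-ol F3 (mainly the equatorial 3β alcohol; the centre is removed afterwards). NaH, CS2 and then MeI in THF convert it into the O-alkyl S-methyl dithiocarbonate, O-[(3S,5R,9S,10R,14S)-14,15-(isopropylidenedioxy)labda-7,13(16)-dien-3-yl] S-methyl carbonodithioate F4. Bu3SnH with AIBN in toluene at 110 °C (Barton–McCombie deoxygenation) then gives 32 under neutral conditions.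

**Further compounds**

F1 | step 19 | tert-butyl({3-[(2Z,4R)-4-chloro-7-[(4S)-2,2-dimethyl-1,3-dioxolan-4-yl]-3-methylocta-2,7-dien-1-yl]-2,4-dimethylphenyl}oxy)dimethylsilane | C=C(CC[C@@H](Cl)/C(C)=C\Cc1c(C)ccc(O[Si](C)(C)C(C)(C)C)c1C)[C@H]1COC(C)(C)O1
F2 | step 21 | 14,15-(isopropylidenedioxy)-3-(trimethylsilyloxy)-19-norlabda-3,7,13(16)-triene, H5 α | C=C(CC[C@H]1C(C)=CC[C@H]2C(C)=C(O[Si](C)(C)C)CC[C@]12C)[C@H]1COC(C)(C)O1
F3 | step 22 | (3S,5R,9S,10R,14S)-14,15-(isopropylidenedioxy)labda-7,13(16)-dien-3-ol | C=C(CC[C@H]1C(C)=CC[C@H]2C(C)(C)[C@@H](O)CC[C@]12C)[C@H]1COC(C)(C)O1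
F4 | step 22 | O-[(3S,5R,9S,10R,14S)-14,15-(isopropylidenedioxy)labda-7,13(16)-dien-3-yl] S-methyl carbonodithioate | C=C(CC[C@H]1C(C)=CC[C@H]2C(C)(C)[C@@H](OC(=S)SC)CC[C@]12C)[C@H]1COC(C)(C)O1
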